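A molecule of coupling partner is the one I follow: it removes one substrate molecule, left-handed or right-handed, and the excess is made at that fork.

| flask | left-handed substrate | right-handed substrate | coupling partner | racemization catalyst | added ligand | remark | time |
|---|---|---|---|---|---|---|---|
| north-east | 5 mM | 5 mM | 11 mM | 0.19 mM | 0.15 mM | run made earlier |  |
| north | 5 mM | 5 mM | 11 mM | 0.29 mM | 0.30 mM | run made earlier |  |
| Sunday's | 5.0 mM | 5.0 mM | 11.0 mM | 0.29 mM | 0.15 mM |  | 5.0 min |
| Wednesday's | 5.0 mM | 5.0 mM | 3.00 mM | 0.29 mM | 0.15 mM |  | 5.0 min |

| run | time / min | right-handed substrate / % | left-handed substrate / % | left-handed product / % |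
|---|---|---|---|---|
| north-east | 0.250 | 44.3 | 8.5 | 26.4 |
| north-east | 0.500 | 44.1 | 0 | 27.4 |
| north-east | 1.33 | 36.8 | 1.2 | 33.0 |
| north-east | 3.00 | 27.4 | 0 | 34.9 |
| north | 0.417 | 42.8 | 3.4 | 28.9 |
| north | 1.00 | 39.3 | 0 | 29.6 |
| north | 2.00 | 34.5 | 0 | 33.4 |
| north | 3.00 | 27.6 | 1.2 | 35.5 |

(scatter of a reading: 1 percentage point)

- coupling partner is single-handed; left-handed substrate and right-handed substrate are mirror images of each other, charged as a racemate, each of them at the stated concentration
- steps that have been proposed: coupling partner + left-handed substrate -> left-handed product; coupling partner + right-handed substrate -> right-handed product; left-handed substrate + racemization catalyst <-> right-handed substrate + racemization catalyst; left-handed product <-> right-handed product; racemization catalyst + added ligand <-> idle complex; racemization catalyst -> spent catalyst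
- an excess is the difference of the two amounts in percent of their sum
- an excess is below zero if the other one leads
- the handed part of coupling partner does not stay in what it makes, so the products of the two hands are mirror images too

- which one finishes higher in excess of right-handed substrate over left-handed substrate among what is left of the two ("neither" within 2 percentage points) (Sunday's / Wednesday's / neither)
- excess of right-handed substrate over left-handed substrate among what is left of the two at the end, Sunday's
- excess of right-handed substrate over left-handed substrate among what is left of the two at the end, Wednesday's

The substrates give the odds. Partner is common to both hands, so as long as no substrate changes hand the logarithm of what survives of the left hand over that of the right is the selectivity factor, and the first row of the north run reads 17.3. At the fork the left hand wins with chance 94.5 % at the start. On Wednesday's the partner is the limiting reagent, 30.0 % of the pair charged, and if the left hand paid for all of it the chance at the end would be 87.4 %. The mean of these two I call the left-hand share, the part of the used partner that lands on the left-handed substrate: 90.9 %. The left-hand share minus its complement, times the partner charge, over what the pair keeps, gives 35.1 % on Wednesday's.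

But one row is thin. The north-east row reads 14.6, which moves that excess to 33.9 %. Is the time enough? Taking the 2.00 mM of left-handed substrate that the charges leave if the left hand pays for all the partner, and the north-east first row for the rate, Wednesday's partner has a pseudo-first-order half-life that reads near 0.538 min, well inside 5.0 min.

The harder doubt is racemization afterwards. Suppose the ligand ties up one catalyst each and the rest lasts. The north-east run then has 0.0400 mM of free catalyst and the north run none, and right-handed substrate at 3.00 min differs between them by 0.2 percentage points, with each reading scattered by 1 point, so this is weak. Read as a drift of 0.00242 min⁻¹ and scaled to Wednesday's free catalyst, it keeps 91.9 % of the excess. I commit to 32.3 %, with more erosion possible.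

Taken at that share, the left hand of Sunday's asks about 5.50 mM of partner and Sunday's has 11.0 mM; the north reading at 3.00 min gives an excess of 91.7 %, and I expect Sunday's above that.

The forecast names Sunday's, with 90 % on Sunday's and 17 % on Wednesday's: “partner is exhausted within about 2 min at an excess near 37%, then racemization erodes it to about 17%”.

The flask gives 99.9 % on Sunday's and 36.9 % on Wednesday's, so Sunday's finishes higher. On Wednesday's at 5.00 min, 0.126 % of the catalyst charged is racemization catalyst, 21.6 % idle complex and 78.3 % spent catalyst. The left-hand share, applied to Wednesday's partner, takes the left-handed substrate to 22.7 % of the pair, and the flask holds 22.1 %.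

    coupling partner + left-handed substrate → left-handed product (k = 17.4 M⁻¹ s⁻¹)
    coupling partner + right-handed substrate → right-handed product (k = 0.657 M⁻¹ s⁻¹)
    left-handed substrate + racemization catalyst ⇌ right-handed substrate + racemization catalyst, rate k3*[racemization catalyst]*[left-handed substrate] forward; the back reaction follows from the equilibrium constant (k = 68.8 M⁻¹ s⁻¹)
    left-handed product ⇌ right-handed product (k = 0.139 s⁻¹)
    racemization catalyst + added ligand ⇌ idle complex (K = 6.40 × 10⁵ M⁻¹, k = 1330 M⁻¹ s⁻¹)
    racemization catalyst → spent catalyst (k = 0.243 s⁻¹)

A neighbour of Sunday's charged with 2.8 mM of partner gets 31.8 % from the same share. Its computed excess is 33.6 %.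

The data are calculated for substances that don't exist; scatter was added.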